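**Retrosynthetic overview**

- The target is disconnected at the C10–O ester bond: the last step is a regioselective palmitoylation of the exocyclic C10 hydroxyl of an oxolane diol.
- The oxolane (O1, C11, C12, C13, C14) is the only ring. It is closed in one enzymatic operation from a skipped cis,cis-bis-epoxide: hydration at C13, then attack of the freed C14 hydroxyl on C11.
- The bis-epoxide is disconnected at C8–C9: a bis-epoxy triflate is coupled with oct-7-enylmagnesium bromide under copper catalysis.
- The bis-epoxy alcohol comes from two reagent-controlled Katsuki–Sharpless epoxidations of Z-allylic alcohols (same tartrate both times), joined through C11–C12 by an epoxy triflate/acetylide coupling and a Lindlar reduction, starting from oct-2-yn-1-ol.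
- Feature the plan rests on: the four oxygen-bearing carbons C10, C11, C13, C14 sit around the lone methylene C12, with O1 bridging C11 and C14 — the imprint of a methylene-interrupted bis-epoxide opened twice with inversion.

Key step: step 9

Remarks on the chemistry:
- Locants C1–C19 follow the nonadec-1-ene chain (C1 = vinyl CH2) throughout.
- The two oxiranes of the key precursor have mirror-image local configurations (C11 S, C13 R). One chiral catalyst acting on the Z,Z-diene cannot set both, so they are built one after the other from allylic alcohols.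
- Assumption: the hydrolase for step 9 is chosen by screening a panel of recombinant soluble and microbial epoxide hydrolases on the bis-epoxide; no single named enzyme is presupposed.

**Route**

Step 1
Reactants: 1 oct-2-yn-1-ol
Product: 2 (Z)-oct-2-en-1-ol
Conditions: H2 (1 atm), Pd/CaCO3 poisoned with Pb(OAc)2 (Lindlar catalyst), quinoline, hexane, rt
Reagents that add atoms: none
Why: Lindlar semi-hydrogenation delivers both hydrogens to the same face of the alkyne on the poisoned palladium surface and stops at the Z-alkene.

Step 2
Reactants: 2 (Z)-oct-2-en-1-ol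
Product: 3 [(2R,3S)-3-pentyloxiran-2-yl]methanol
Conditions: Ti(OiPr)4 (0.15 equiv), D-(−)-diethyl tartrate (0.2 equiv), t-BuOOH (anhydrous, in decane), 4 Å molecular sieves, CH2Cl2, −20 °C
Reagents that add atoms: tert-butyl hydroperoxide, CC(C)(C)OO
Why: Katsuki–Sharpless asymmetric epoxidation: the titanium–tartrate complex binds the allylic alkoxide and transfers the peroxide oxygen to one alkene face, and with D-(−)-tartrate a Z-allylic alcohol should give the (2R,3S)-cis-epoxy alcohol, which fixes C13 (R) and C14 (S).

Step 3
Reactants: 3 [(2R,3S)-3-pentyloxiran-2-yl]methanol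
Product: 4 [(2R,3S)-3-pentyloxiran-2-yl]methyl trifluoromethanesulfonate
Conditions: Tf2O, 2,6-lutidine, CH2Cl2, −78 °C; cold aqueous work-up, used at once
Reagents that add atoms: trifluoromethanesulfonic anhydride, O=S(=O)(OS(=O)(=O)C(F)(F)F)C(F)(F)F
Why: O-sulfonylation of the primary alcohol with a hindered base at low temperature leaves the oxirane and both stereocentres untouched and gives the most reactive primary electrophile for the next step.

Step 4
Reactants: 4 [(2R,3S)-3-pentyloxiran-2-yl]methyl trifluoromethanesulfonate; 5 tert-butyldimethyl(prop-2-yn-1-yloxy)silane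
Product: 8 4-[(2R,3S)-3-pentyloxiran-2-yl]but-2-yn-1-ol, via lithium acetylide 6 (not isolated), via silyl ether 7 (not isolated)
Conditions: 5, n-BuLi, THF, −78 °C; then 4, DMPU, −78 → −20 °C; then TBAF, 0 °C → rt
Reagents that add atoms: none
Why: SN2 alkylation of a lithium acetylide by a primary triflate (forms C11–C12) is much faster at −78 °C than attack on the dialkyl oxirane, so the cis-epoxide is carried through unchanged, and fluoride then removes the silyl ether in the same flask.

Step 5
Reactants: 8 4-[(2R,3S)-3-pentyloxiran-2-yl]but-2-yn-1-ol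
Product: 9 (2Z)-4-[(2R,3S)-3-pentyloxiran-2-yl]but-2-en-1-ol
Conditions: H2 (1 atm), Pd/CaCO3 poisoned with Pb(OAc)2 (Lindlar catalyst), quinoline, EtOAc, rt
Reagents that add atoms: none
Why: Lindlar semi-hydrogenation gives the Z-allylic alcohol by syn hydrogen delivery, and the oxirane is inert to hydrogen over the poisoned catalyst.

Step 6
Reactants: 9 (2Z)-4-[(2R,3S)-3-pentyloxiran-2-yl]but-2-en-1-ol
Product: 10 [(2R,3S)-3-{[(2R,3S)-3-pentyloxiran-2-yl]methyl}oxiran-2-yl]methanol
Conditions: Ti(OiPr)4 (0.15 equiv), D-(−)-diethyl tartrate (0.2 equiv), t-BuOOH (anhydrous, in decane), 4 Å molecular sieves, CH2Cl2, −20 °C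
Reagents that add atoms: tert-butyl hydroperoxide, CC(C)(C)OO
Why: A second Katsuki–Sharpless epoxidation under reagent control of D-(−)-tartrate should set C10 (R) and C11 (S) with cis geometry, the existing oxirane lying beyond the allylic position and not overriding the catalyst; residual minor enantiomer from step 2 is converted here into a diastereomer that can in principle be removed.

Step 7
Reactants: 10 [(2R,3S)-3-{[(2R,3S)-3-pentyloxiran-2-yl]methyl}oxiran-2-yl]methanol
Product: 11 [(2R,3S)-3-{[(2R,3S)-3-pentyloxiran-2-yl]methyl}oxiran-2-yl]methyl trifluoromethanesulfonate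
Conditions: Tf2O, 2,6-lutidine, CH2Cl2, −78 °C; cold aqueous work-up, used at once
Reagents that add atoms: trifluoromethanesulfonic anhydride, O=S(=O)(OS(=O)(=O)C(F)(F)F)C(F)(F)F
Why: O-sulfonylation of the only hydroxyl (C9) under non-nucleophilic, cold conditions activates C9 without touching either oxirane.

Step 8
Reactants: 11 [(2R,3S)-3-{[(2R,3S)-3-pentyloxiran-2-yl]methyl}oxiran-2-yl]methyl trifluoromethanesulfonate; 12 8-bromooct-1-ene
Product: 14 (10R,11S,13R,14S)-10,11:13,14-diepoxynonadec-1-ene, via oct-7-enylmagnesium bromide 13 (not isolated)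
Conditions: 12, Mg, THF, rt; then 11, CuBr·SMe2 (10 mol%), Et2O–THF, −78 → −40 °C; chromatography on Et3N-deactivated silica
Reagents that add atoms: none
Why: Copper-catalysed sp3–sp3 coupling of a Grignard reagent with a primary triflate (forms C8–C9): the transient organocopper species displaces the triflate at −78 °C far faster than it opens a dialkyl oxirane, and no stereocentre is involved.

Step 9
Reactants: 14 (10R,11S,13R,14S)-10,11:13,14-diepoxynonadec-1-ene
Product: 16 (10R,11R,13S,14S)-11,14-epoxynonadec-1-ene-10,13-diol, via epoxy diol 15 (not isolated)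
Conditions: recombinant soluble epoxide hydrolase (selected by screening for attack at C13), phosphate buffer pH 7.4, DMSO (5% v/v), 30 °C; then citrate buffer pH 5, rt, if 15 persists
Reagents that add atoms: water, O
Why: The hydrolase adds its active-site aspartate to C13 anti to the oxirane oxygen and the alkyl–enzyme ester is then hydrolysed, which gives epoxy diol 15 with net inversion at C13 (R to S) and the C14–O bond untouched; the freed C14 hydroxyl then attacks C11 of the neighbouring oxirane from the back, forming O1–C11 with inversion (S to R), while C10 keeps its oxygen and its R configuration. The closest known reaction is the soluble-epoxide-hydrolase hydration of methylene-interrupted cis,cis-diepoxy fatty esters, whose epoxy diols close to oxolane diols. The one ring, the oxolane O1–C11–C12–C13–C14, closes in the 5-exo-tet mode, the other conceivable closures (four-membered from O13 to C11, 5-endo from O13 to C10, 6-endo from O14 to C10) being disfavoured. C13 is set by the anti attack on a cis-oxirane of fixed configuration and C11 by the anti opening of the second cis-oxirane, so both new centres and the threo, threo, 2,5-trans pattern follow from the substrate built in steps 2 and 6. The step needs site selectivity for C13 over C11, C10 and C14: a hydrolase with a consistent preference for one configuration of oxirane carbon narrows the choice to the two R-configured carbons C13 and C10, and the pentyl-versus-nonenyl recognition that picks C13 has to come from the screened enzyme, because the substrate carries no hydroxyl or other handle that could bias it.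

Step 10
Reactants: 16 (10R,11R,13S,14S)-11,14-epoxynonadec-1-ene-10,13-diol; 17 hexadecanoyl chloride
Product: 18 (1R)-1-[(2R,4S,5S)-4-hydroxy-5-pentyloxolan-2-yl]dec-9-en-1-yl hexadecanoate
Conditions: 17 (1.0 equiv, slow addition), 2,4,6-collidine, CH2Cl2, −78 → −20 °C
Reagents that add atoms: none
Why: O-acylation by an acyl chloride with a hindered pyridine base and no nucleophilic catalyst is sterically controlled: the exocyclic C10 hydroxyl is a free rotor that can hydrogen-bond to O1, whereas the ring C13 hydroxyl is held cis to the C14 pentyl group and anti to O1, so the monoester should form mainly at C10 (both are secondary, hence low temperature and limiting acyl chloride); no stereocentre is touched and the trans-disposed 10- and 13-oxygens cannot exchange the acyl group.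

**Compound list**

1 | oct-2-yn-1-ol | CCCCCC#CCO | starting material
2 | (Z)-oct-2-en-1-ol | CCCCC/C=C\CO | intermediate
3 | [(2R,3S)-3-pentyloxiran-2-yl]methanol | OC[C@H]1O[C@H]1CCCCC | intermediate
4 | [(2R,3S)-3-pentyloxiran-2-yl]methyl trifluoromethanesulfonate | FC(F)(F)S(=O)(=O)OC[C@H]1O[C@H]1CCCCC | intermediate
5 | tert-butyldimethyl(prop-2-yn-1-yloxy)silane | C#CCO[Si](C)(C)C(C)(C)C | starting material
6 | lithium 3-{[tert-butyl(dimethyl)silyl]oxy}prop-1-yn-1-ide | [Li]C#CCO[Si](C)(C)C(C)(C)C | intermediate
7 | tert-butyldimethyl({4-[(2R,3S)-3-pentyloxiran-2-yl]but-2-yn-1-yl}oxy)silane | CC(C)(C)[Si](C)(C)OCC#CC[C@H]1O[C@H]1CCCCC | intermediate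
8 | 4-[(2R,3S)-3-pentyloxiran-2-yl]but-2-yn-1-ol | OCC#CC[C@H]1O[C@H]1CCCCC | intermediate
9 | (2Z)-4-[(2R,3S)-3-pentyloxiran-2-yl]but-2-en-1-ol | OC/C=C\C[C@H]1O[C@H]1CCCCC | intermediate
10 | [(2R,3S)-3-{[(2R,3S)-3-pentyloxiran-2-yl]methyl}oxiran-2-yl]methanol | OC[C@H]1O[C@H]1C[C@H]1O[C@H]1CCCCC | intermediate
11 | [(2R,3S)-3-{[(2R,3S)-3-pentyloxiran-2-yl]methyl}oxiran-2-yl]methyl trifluoromethanesulfonate | FC(F)(F)S(=O)(=O)OC[C@H]1O[C@H]1C[C@H]1O[C@H]1CCCCC | intermediate
12 | 8-bromooct-1-ene | C=CCCCCCCBr | starting material
13 | oct-7-en-1-ylmagnesium bromide | C=CCCCCCC[Mg]Br | intermediate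
14 | (10R,11S,13R,14S)-10,11:13,14-diepoxynonadec-1-ene | C=CCCCCCCC[C@H]1O[C@H]1C[C@H]1O[C@H]1CCCCC | intermediate
15 | (10R,11S,13S,14S)-10,11-epoxynonadec-1-ene-13,14-diol | C=CCCCCCCC[C@H]1O[C@H]1C[C@H](O)[C@@H](O)CCCCC | intermediate
16 | (10R,11R,13S,14S)-11,14-epoxynonadec-1-ene-10,13-diol, i.e. (2S,3S,5R)-5-[(1R)-1-hydroxydec-9-en-1-yl]-2-pentyloxolan-3-ol | C=CCCCCCCC[C@@H](O)[C@H]1C[C@H](O)[C@H](CCCCC)O1 | intermediate
17 | hexadecanoyl chloride (palmitoyl chloride) | CCCCCCCCCCCCCCCC(=O)Cl | starting material
18 | (1R)-1-[(2R,4S,5S)-4-hydroxy-5-pentyloxolan-2-yl]dec-9-en-1-yl hexadecanoate | C=CCCCCCCC[C@@H](OC(=O)CCCCCCCCCCCCCCC)[C@H]1C[C@H](O)[C@H](CCCCC)O1 | target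

**Step count and risks**

Total step count: 10. Longest linear sequence: 10 steps (1 to 18); compounds 5, 12 and 17 are commercial and enter directly.

Steps most likely to fail:

1. Step 9 (key step). What may go wrong: hydration starts at the wrong oxirane carbon (C11, C10 or C14), the very lipophilic substrate is turned over too slowly, or the second oxirane of 15 is hydrolysed before it cyclises. Fallback: enzymatic site control is given up for Brønsted-acid catalysis followed by separation. The fallback sets out from 14 and returns at 16. Compound 14 is stirred with dilute HClO4 in THF–water at 0 °C to rt; protonated oxiranes are opened by water with inversion and each diol closes 5-exo as in the main route, but the four oxirane carbons are no longer distinguished. Compound 16 is then expected beside (10R,11R,13S,14S)-10,13-epoxynonadec-1-ene-11,14-diol F1 (water at C11), (10R,11R,13R,14R)-11,14-epoxynonadec-1-ene-10,13-diol F2 (water at C14) and (10S,11S,13S,14S)-10,13-epoxynonadec-1-ene-11,14-diol F3 (water at C10). Compound 16 is isolated by preparative HPLC and carried into step 10.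

2. Step 10. What may go wrong: insufficient discrimination between the two secondary hydroxyls, i.e. acylation of the ring hydroxyl at C13 and double acylation. Fallback: direct acylation is replaced by a protecting-group exchange that uses the much stronger steric discrimination of a bulky silyl chloride. It sets out from 16 and returns at 18. TBSCl (1.05 equiv) and imidazole in DMF at 0 °C silylate the more accessible exocyclic hydroxyl to give (2S,3S,5R)-5-[(1R)-1-{[tert-butyl(dimethyl)silyl]oxy}dec-9-en-1-yl]-2-pentyloxolan-3-ol F4. Chloroacetic anhydride and pyridine in CH2Cl2 at 0 °C mask the ring hydroxyl as (2S,3S,5R)-5-[(1R)-1-{[tert-butyl(dimethyl)silyl]oxy}dec-9-en-1-yl]-2-pentyloxolan-3-yl chloroacetate F5. HF·pyridine in THF at 0 °C removes the silyl group and gives (2S,3S,5R)-5-[(1R)-1-hydroxydec-9-en-1-yl]-2-pentyloxolan-3-yl chloroacetate F6. Acylation with 17, pyridine and catalytic DMAP in CH2Cl2 gives (1R)-1-[(2R,4S,5S)-4-(chloroacetoxy)-5-pentyloxolan-2-yl]dec-9-en-1-yl hexadecanoate F7. Thiourea and NaHCO3 in ethanol at 50 °C then cleave only the chloroacetate and leave 18.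

3. Step 8. What may go wrong: the triflate decomposes before coupling, or an oxirane is lost through opening by bromide, magnesium salts or the organocopper species. Fallback: the labile triflate and the Grignard reagent are replaced by an isolable sulfonate and a stoichiometric lithium dialkylcuprate, so that no magnesium halide is present. It sets out from 10 (with 12 as chain source) and returns at 14. Compound 10 is converted with TsCl, Et3N and catalytic DMAP in CH2Cl2 at 0 °C into [(2R,3S)-3-{[(2R,3S)-3-pentyloxiran-2-yl]methyl}oxiran-2-yl]methyl 4-methylbenzenesulfonate F8, which can be purified and stored. Compound 12 is lithiated with lithium metal in Et2O at −10 °C to oct-7-en-1-yllithium F9, and CuI (0.5 equiv) in Et2O at −30 °C turns this into lithium di(oct-7-en-1-yl)cuprate F10. The cuprate F10 displaces the tosylate of F8 in Et2O at −40 °C and gives 14.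

**Further compounds**

F1 | step 9 | (10R,11R,13S,14S)-10,13-epoxynonadec-1-ene-11,14-diol | C=CCCCCCCC[C@@H]1[C@H](O)C[C@H](O1)[C@@H](O)CCCCC
F2 | step 9 | (10R,11R,13R,14R)-11,14-epoxynonadec-1-ene-10,13-diol | C=CCCCCCCC[C@@H](O)[C@H]1C[C@@H](O)[C@@H](CCCCC)O1
F3 | step 9 | (10S,11S,13S,14S)-10,13-epoxynonadec-1-ene-11,14-diol | C=CCCCCCCC[C@H]1[C@@H](O)C[C@H](O1)[C@@H](O)CCCCC
F4 | step 10 | (2S,3S,5R)-5-[(1R)-1-{[tert-butyl(dimethyl)silyl]oxy}dec-9-en-1-yl]-2-pentyloxolan-3-ol | C=CCCCCCCC[C@@H](O[Si](C)(C)C(C)(C)C)[C@H]1C[C@H](O)[C@H](CCCCC)O1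
F5 | step 10 | (2S,3S,5R)-5-[(1R)-1-{[tert-butyl(dimethyl)silyl]oxy}dec-9-en-1-yl]-2-pentyloxolan-3-yl chloroacetate | C=CCCCCCCC[C@@H](O[Si](C)(C)C(C)(C)C)[C@H]1C[C@H](OC(=O)CCl)[C@H](CCCCC)O1
F6 | step 10 | (2S,3S,5R)-5-[(1R)-1-hydroxydec-9-en-1-yl]-2-pentyloxolan-3-yl chloroacetate | C=CCCCCCCC[C@@H](O)[C@H]1C[C@H](OC(=O)CCl)[C@H](CCCCC)O1
F7 | step 10 | (1R)-1-[(2R,4S,5S)-4-(chloroacetoxy)-5-pentyloxolan-2-yl]dec-9-en-1-yl hexadecanoate | C=CCCCCCCC[C@@H](OC(=O)CCCCCCCCCCCCCCC)[C@H]1C[C@H](OC(=O)CCl)[C@H](CCCCC)O1
F8 | step 8 | [(2R,3S)-3-{[(2R,3S)-3-pentyloxiran-2-yl]methyl}oxiran-2-yl]methyl 4-methylbenzenesulfonate | Cc1ccc(cc1)S(=O)(=O)OC[C@H]1O[C@H]1C[C@H]1O[C@H]1CCCCC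
F9 | step 8 | oct-7-en-1-yllithium | [Li]CCCCCCC=C
F10 | step 8 | lithium di(oct-7-en-1-yl)cuprate | [Li+].C=CCCCCCC[Cu-]CCCCCCC=C
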